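**Assumption:** 2,3-dimethoxy-1,4-benzoquinone (1) and (2-bromoallyl)trimethylsilane (4) are bought as catalogue compounds. The target's single stereocentre, C3 of the chroman, is (S) by CIP analysis of the given SMILES.

## Retrosynthetic overview

1. 12 ⇐ 10: acid release of the ring A phenol and the ring B hydroquinone, then aerobic oxidation of the hydroquinone to the quinone.
2. 10 ⇐ 9: the pyran O1–C2 bond by enantioselective anti-Markovnikov hydroetherification of a 1,1-disubstituted alkene; the same step sets C3 as (S).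
3. 9 ⇐ 8 ⇐ 1 + 7: the C4–C4a bond by conjugate allylation of quinone 1 (becomes ring A), then selective Boc protection of the remote OH.
4. 7 ⇐ 3 + 4: the aryl–vinyl bond by ortho-lithiation/Negishi coupling; 3 is the bis-MOM hydroquinone of the same quinone 1 (becomes ring B).
5. Ring order: rings A and B are both bought as 1; the pyran ring is the only ring made (step 5).

## Route

**Step 1**
Reactants: 1 2,3-dimethoxy-1,4-benzoquinone
Product: 3 1,4-bis(methoxymethoxy)-2,3-dimethoxybenzene, via 2,3-dimethoxyhydroquinone 2 (not isolated)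
Conditions: H2 (1 atm), Pd/C (5 mol %), THF, rt; filter under Ar; then NaH (2.5 equiv), MOMCl (2.4 equiv), THF/DMF, 0 °C → rt
Reagents that add atoms: chloromethyl methyl ether, COCCl
Why: Catalytic hydrogenation reduces the quinone to the hydroquinone, and Williamson O-alkylation of both unhindered phenoxides with MOMCl gives the bis-acetal; no stereocentre is involved.

**Step 2**
Reactants: 3 1,4-bis(methoxymethoxy)-2,3-dimethoxybenzene; 4 (2-bromoallyl)trimethylsilane
Product: 7 {2-[2,5-bis(methoxymethoxy)-3,4-dimethoxyphenyl]prop-2-en-1-yl}trimethylsilane, via aryllithium 5 (not isolated), via arylzinc chloride 6 (not isolated)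
Conditions: n-BuLi (1.1 equiv), TMEDA, THF, −20 → 0 °C; ZnCl2 (1.2 equiv), 0 °C → rt; then 4 (1.2 equiv), Pd(OAc)2 (2 mol %), SPhos (4 mol %), 50 °C
Reagents that add atoms: none
Why: Directed ortho-metalation next to OMOM (the two free ring positions are equivalent), transmetalation to zinc and Negishi cross-coupling at the vinyl bromide of 4 give the 2-arylallylsilane; the allylic C–Si bond is inert to these conditions.

**Step 3**
Reactants: 7 {2-[2,5-bis(methoxymethoxy)-3,4-dimethoxyphenyl]prop-2-en-1-yl}trimethylsilane; 1 2,3-dimethoxy-1,4-benzoquinone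
Product: 8 5-{2-[2,5-bis(methoxymethoxy)-3,4-dimethoxyphenyl]prop-2-en-1-yl}-2,3-dimethoxybenzene-1,4-diol
Conditions: 1 (1.0 equiv), BF3·OEt2 (1.2 equiv), CH2Cl2, −78 °C; add 7 (1.1 equiv), 1 h; degassed aqueous work-up under Ar
Reagents that add atoms: none
Why: Hosomi–Sakurai conjugate allylation: the CH2 terminus of the allylsilane attacks C5 of the BF3-activated quinone (C5 and C6 are equivalent), the aryl-stabilised β-silyl cation loses Me3Si, and enolisation aromatises to the allylhydroquinone; aryl MOM ethers are expected to survive BF3 at −78 °C for this short time.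

**Step 4**
Reactants: 8 5-{2-[2,5-bis(methoxymethoxy)-3,4-dimethoxyphenyl]prop-2-en-1-yl}-2,3-dimethoxybenzene-1,4-diol
Product: 9 tert-butyl 5-{2-[2,5-bis(methoxymethoxy)-3,4-dimethoxyphenyl]prop-2-en-1-yl}-4-hydroxy-2,3-dimethoxyphenyl carbonate
Conditions: Boc2O (1.05 equiv), DMAP (5 mol %), CH2Cl2, −40 → −20 °C, Ar
Reagents that add atoms: di-tert-butyl dicarbonate, CC(C)(C)OC(=O)OC(=O)OC(C)(C)C
Why: DMAP-catalysed carbonate formation with the bulky anhydride should select the remote OH (one ortho substituent) over the OH next to the allyl group (two ortho substituents); this stops hydroquinone autoxidation and makes ring A harder to oxidise in step 5.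

**Step 5**
Reactants: 9 tert-butyl 5-{2-[2,5-bis(methoxymethoxy)-3,4-dimethoxyphenyl]prop-2-en-1-yl}-4-hydroxy-2,3-dimethoxyphenyl carbonate
Product: 10 tert-butyl (3S)-3-[2,5-bis(methoxymethoxy)-3,4-dimethoxyphenyl]-7,8-dimethoxy-3,4-dihydro-2H-chromen-6-yl carbonate
Conditions: 9-mesityl-3,6-di-tert-butyl-10-phenylacridinium tetrafluoroborate (5 mol %), the appropriate enantiomer of 2'-hydroxy-3-(2,4,6-triisopropylphenyl)-1,1'-binaphthalene-2-thiol (10 mol %), 2,6-lutidine (20 mol %), degassed DCE (0.05 M), 450 nm LEDs, −20 °C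
Reagents that add atoms: none
Why: Proposed new method: the excited acridinium oxidises the electron-rich aryl alkene (or the phenol; both converge), the phenol oxygen attacks the CH2 terminus 6-endo and a proton is lost to lutidine to give the tertiary benzylic C3 radical, and the enantio-determining step is hydrogen-atom transfer to one face of that radical from the aryl thiol in the binaphthyl pocket (S–H about 79 kcal/mol against about 84 for the new C–H; the thiyl radical is reduced by the acridine radical and reprotonated), which sets (S) at C3 under catalyst control; the closest known reaction types are the racemic acridinium/thiol anti-Markovnikov hydroetherification of alkenols and chiral-thiol-controlled enantioselective hydrogen-atom transfer in radical hydroamination.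

**Step 6**
Reactants: 10 tert-butyl (3S)-3-[2,5-bis(methoxymethoxy)-3,4-dimethoxyphenyl]-7,8-dimethoxy-3,4-dihydro-2H-chromen-6-yl carbonate
Product: 12 5-[(3S)-6-hydroxy-7,8-dimethoxy-3,4-dihydro-2H-chromen-3-yl]-2,3-dimethoxycyclohexa-2,5-diene-1,4-dione, via triphenol 11 (not isolated)
Conditions: HCl (3 M in MeOH), 40 °C; concentrate; then O2 (1 atm), MeCN/pH 7 phosphate buffer, rt
Reagents that add atoms: none
Why: Acid methanolysis of the two MOM acetals and acidolysis of the aryl Boc carbonate give triphenol 11, whose ring B para-hydroquinone autoxidises to the quinone while the ring A mono-ether phenol cannot form a quinone without C–O cleavage; C3 is untouched, and neutral pH avoids quinone-methide tautomerisation.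

## Compound list

1 | 2,3-dimethoxy-1,4-benzoquinone | COC1=C(OC)C(=O)C=CC1=O | starting material
2 | 2,3-dimethoxybenzene-1,4-diol | COc1c(O)ccc(O)c1OC | intermediate
3 | 1,4-bis(methoxymethoxy)-2,3-dimethoxybenzene | COCOc1ccc(OCOC)c(OC)c1OC | intermediate
4 | (2-bromoallyl)trimethylsilane | C=C(Br)C[Si](C)(C)C | starting material
5 | [2,5-bis(methoxymethoxy)-3,4-dimethoxyphenyl]lithium | [Li]c1cc(OCOC)c(OC)c(OC)c1OCOC | intermediate
6 | [2,5-bis(methoxymethoxy)-3,4-dimethoxyphenyl]zinc chloride | Cl[Zn]c1cc(OCOC)c(OC)c(OC)c1OCOC | intermediate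
7 | {2-[2,5-bis(methoxymethoxy)-3,4-dimethoxyphenyl]prop-2-en-1-yl}trimethylsilane | C=C(C[Si](C)(C)C)c1cc(OCOC)c(OC)c(OC)c1OCOC | intermediate
8 | 5-{2-[2,5-bis(methoxymethoxy)-3,4-dimethoxyphenyl]prop-2-en-1-yl}-2,3-dimethoxybenzene-1,4-diol | C=C(Cc1cc(O)c(OC)c(OC)c1O)c1cc(OCOC)c(OC)c(OC)c1OCOC | intermediate
9 | tert-butyl 5-{2-[2,5-bis(methoxymethoxy)-3,4-dimethoxyphenyl]prop-2-en-1-yl}-4-hydroxy-2,3-dimethoxyphenyl carbonate | C=C(Cc1cc(OC(=O)OC(C)(C)C)c(OC)c(OC)c1O)c1cc(OCOC)c(OC)c(OC)c1OCOC | intermediate
10 | tert-butyl (3S)-3-[2,5-bis(methoxymethoxy)-3,4-dimethoxyphenyl]-7,8-dimethoxy-3,4-dihydro-2H-chromen-6-yl carbonate | COCOc1cc([C@H]2COc3c(cc(OC(=O)OC(C)(C)C)c(OC)c3OC)C2)c(OCOC)c(OC)c1OC | intermediate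
11 | 5-[(3S)-6-hydroxy-7,8-dimethoxy-3,4-dihydro-2H-chromen-3-yl]-2,3-dimethoxybenzene-1,4-diol | COc1c(O)cc([C@H]2COc3c(cc(O)c(OC)c3OC)C2)c(O)c1OC | intermediate
12 | 5-[(3S)-6-hydroxy-7,8-dimethoxy-3,4-dihydro-2H-chromen-3-yl]-2,3-dimethoxycyclohexa-2,5-diene-1,4-dione (CNP0302517.1) | COC1=C(OC)C(=O)C([C@H]2COc3c(cc(O)c(OC)c3OC)C2)=CC1=O | target

## Step count and risks

Total step count: 6. Longest linear sequence: 6 steps (1 → 3 → 7 → 8 → 9 → 10 → 12); quinone 1 enters a second time in step 3 as a bought material.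

**Step 5 (the proposed new hydroetherification).** The risks are low ee from a thiol that has never been tested, allylic deprotonation of the radical cation (alkene isomerisation), and unproductive oxidation of the other electron-rich rings. Which thiol antipode gives (S) has to be found in the first run. The fallback uses known chemistry only, sets out from 9 and comes back at 10. Compound 9 is hydroborated under copper hydride catalysis (CuCl, DTBM-SEGPHOS in the enantiomer that gives the (S)-boronate, catalytic NaOt-Bu, HBpin, toluene, rt). This is the established enantioselective anti-Markovnikov hydroboration of 1,1-disubstituted aryl alkenes and gives tert-butyl 5-[(2S)-2-[2,5-bis(methoxymethoxy)-3,4-dimethoxyphenyl]-3-(4,4,5,5-tetramethyl-1,3,2-dioxaborolan-2-yl)propyl]-4-hydroxy-2,3-dimethoxyphenyl carbonate F1. Oxidation with NaBO3·4H2O in THF/water gives tert-butyl 5-[(2S)-2-[2,5-bis(methoxymethoxy)-3,4-dimethoxyphenyl]-3-hydroxypropyl]-4-hydroxy-2,3-dimethoxyphenyl carbonate F2. Mitsunobu cyclisation (PPh3, DIAD, THF, 0 °C) then closes the O1–C2 bond at the CH2 carbon without touching C3 and gives 10.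

**Step 3 (quinone allylation).** The stabilised β-silyl cation may be trapped by oxygen ([3+2] annulation to a dihydrobenzofuran) instead of losing silicon, and BF3 may cut a MOM group. The fallback reverses the order of the two C–C bonds; it sets out from 1, 4 and aryllithium 5 and comes back at 8. Quinone 1 is allylated with the deactivated silane 4 itself (TiCl4, CH2Cl2, −78 °C; no acetal and no stabilised cation present) to give 5-(2-bromoprop-2-en-1-yl)-2,3-dimethoxybenzene-1,4-diol F3. Aryllithium 5 is quenched with B(OMe)3 and hydrolysed to [2,5-bis(methoxymethoxy)-3,4-dimethoxyphenyl]boronic acid F4. Suzuki–Miyaura coupling of F3 with F4 (Pd(OAc)2, SPhos, K3PO4, degassed dioxane/water, 60 °C) gives 8.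

**Step 6 (unmasking and oxidation).** Formaldehyde equivalents released from the MOM groups can alkylate the electron-rich rings under acid, and the ring A phenol (a 6-hydroxychroman) may be attacked if the oxidation is pushed. The fallback changes the order to oxidative unmasking with ring A still protected; it sets out from 10 and comes back at 12. Compound 10 is treated with (NH4)2Ce(NO3)6 in MeCN/water at 0 °C, which converts the bis-MOM hydroquinone ether directly to the quinone while the carbonate-deactivated ring A is spared, to give tert-butyl (3S)-3-(4,5-dimethoxy-3,6-dioxocyclohexa-1,4-dien-1-yl)-7,8-dimethoxy-3,4-dihydro-2H-chromen-6-yl carbonate F5. TFA in CH2Cl2 at 0 °C then removes the Boc group to give 12.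

## Further compounds

F1 | step 5 | tert-butyl 5-[(2S)-2-[2,5-bis(methoxymethoxy)-3,4-dimethoxyphenyl]-3-(4,4,5,5-tetramethyl-1,3,2-dioxaborolan-2-yl)propyl]-4-hydroxy-2,3-dimethoxyphenyl carbonate | COCOc1cc([C@H](Cc2cc(OC(=O)OC(C)(C)C)c(OC)c(OC)c2O)CB3OC(C)(C)C(C)(C)O3)c(OCOC)c(OC)c1OC
F2 | step 5 | tert-butyl 5-[(2S)-2-[2,5-bis(methoxymethoxy)-3,4-dimethoxyphenyl]-3-hydroxypropyl]-4-hydroxy-2,3-dimethoxyphenyl carbonate | COCOc1cc([C@H](Cc2cc(OC(=O)OC(C)(C)C)c(OC)c(OC)c2O)CO)c(OCOC)c(OC)c1OC
F3 | step 3 | 5-(2-bromoprop-2-en-1-yl)-2,3-dimethoxybenzene-1,4-diol | C=C(Br)Cc1cc(O)c(OC)c(OC)c1O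
F4 | step 3 | [2,5-bis(methoxymethoxy)-3,4-dimethoxyphenyl]boronic acid | OB(O)c1cc(OCOC)c(OC)c(OC)c1OCOC
F5 | step 6 | tert-butyl (3S)-3-(4,5-dimethoxy-3,6-dioxocyclohexa-1,4-dien-1-yl)-7,8-dimethoxy-3,4-dihydro-2H-chromen-6-yl carbonate | COC1=C(OC)C(=O)C([C@H]2COc3c(cc(OC(=O)OC(C)(C)C)c(OC)c3OC)C2)=CC1=O
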